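**Strategy.** Everything rests on disconnecting the quinone ring (C1, C2, C3, C4, C4a, C8a) of the 2-methyl-3-polyprenyl-1,4-naphthoquinone into a phenyl(methoxy)carbene chromium complex (benzo ring and C1), one of its CO ligands (C4) and a skipped enyne carrying the methyl group and the complete C40 chain (C2, C3). A Dötz benzannulation joins them in one operation, forming C1–C2, C3–C4 and C4–C4a, and oxidative work-up delivers the quinone. The step exploits the unsubstituted benzo ring: both oxygenated carbons end as quinone carbonyls, so either orientation of alkyne insertion gives the target. The enyne is built from (S)-citronellyl bromide and two farnesol-derived units by sulfone alkylations.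

Key step: step 14

Remark: the 27R centre of the target has the spatial arrangement of (S)-citronellol; the descriptor changes only because chain extension reverses the CIP ranking of the two methylene arms. Compounds 1, 5, 14, 16 and 17 are taken as purchased.

**Step 1**
Reactants: 1 (2E,6E)-farnesol
Product: 2 benzyl (2E,6E)-farnesyl ether
Conditions: NaH, BnBr, n-Bu4NI (cat.), THF, 0 °C to rt
Reagents that add atoms: benzyl bromide BrCc1ccccc1
Why: Williamson ether synthesis on the primary allylic alkoxide, which touches no alkene, so both E-alkenes should be retained.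

**Step 2**
Reactants: 2 benzyl (2E,6E)-farnesyl ether
Product: 3 (2E,6E,10E)-12-(benzyloxy)-2,6,10-trimethyldodeca-2,6,10-trien-1-ol
Conditions: SeO2 (cat.), t-BuOOH, salicylic acid (cat.), CH2Cl2, 0 °C to rt, stopped at partial conversion
Reagents that add atoms: tert-butyl hydroperoxide CC(C)(C)OO (oxygen relayed by catalytic selenium dioxide O=[Se]=O)
Why: Sharpless catalytic SeO2 allylic oxidation (ene reaction, then [2,3]-shift) should attack the terminal isopropylidene group at its E-methyl group and give the E-allylic alcohol, the 2,3-alkene being deactivated by the allylic oxygen.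

**Step 3**
Reactants: 3 (2E,6E,10E)-12-(benzyloxy)-2,6,10-trimethyldodeca-2,6,10-trien-1-ol
Product: 4 benzyl (2E,6E,10E)-12-bromofarnesyl ether
Conditions: CBr4, PPh3, CH2Cl2, 0 °C
Reagents that add atoms: carbon tetrabromide BrC(Br)(Br)Br
Why: Appel reaction; SN2 displacement at the primary allylic carbon should give the bromide without allylic transposition or loss of E geometry.

**Step 4**
Reactants: 5 (S)-citronellyl bromide
Product: 6 (S)-citronellyl phenyl sulfone
Conditions: PhSO2Na, n-Bu4NI (cat.), DMF, 60 °C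
Reagents that add atoms: sodium benzenesulfinate [Na+].[O-]S(=O)c1ccccc1
Why: SN2 S-alkylation of the sulfinate by a primary bromide; the stereocentre is two carbons away and is not touched.

**Step 5**
Reactants: 6 (S)-citronellyl phenyl sulfone; 4 benzyl (2E,6E,10E)-12-bromofarnesyl ether
Product: 7 C25 sulfone benzyl ether (both C13 epimers)
Conditions: n-BuLi, THF/DMPU, −78 °C; then 4, −78 to −20 °C
Reagents that add atoms: none
Why: Alkylation of the α-sulfonyl carbanion by the primary allylic bromide (Julia-type sulfone coupling, SN2) should join the citronellyl carbon to the ω-CH2 of the farnesyl unit; the new sulfonyl-bearing centre is an epimer mixture that step 6 erases.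

**Step 6**
Reactants: 7 C25 sulfone benzyl ether
Product: 8 (2E,6E,10E,15R)-3,7,11,15,19-pentamethylicosa-2,6,10,18-tetraen-1-ol
Conditions: Li, EtNH2/THF, −78 °C
Reagents that add atoms: none
Why: Dissolving-metal reduction should cleave the non-allylic C–SO2Ph bond and the benzyl ether in one operation, without reducing the isolated trisubstituted alkenes at −78 °C and without touching the methyl stereocentre two bonds from the carbanion site.

**Step 7**
Reactants: 8 (2E,6E,10E,15R)-3,7,11,15,19-pentamethylicosa-2,6,10,18-tetraen-1-ol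
Product: 9 (2E,6E,10E,15R)-1-bromo-3,7,11,15,19-pentamethylicosa-2,6,10,18-tetraene
Conditions: PBr3, pyridine (cat.), Et2O, −10 °C
Reagents that add atoms: phosphorus tribromide BrP(Br)Br
Why: Bromination of a prenyl-type primary allylic alcohol through its phosphite ester (SN2) should proceed as it does for farnesol, with the E-alkene retained.

**Step 8**
Reactants: 9 (2E,6E,10E,15R)-1-bromo-3,7,11,15,19-pentamethylicosa-2,6,10,18-tetraene
Product: 10 C25 allylic phenyl sulfone
Conditions: PhSO2Na, DMF, rt
Reagents that add atoms: sodium benzenesulfinate [Na+].[O-]S(=O)c1ccccc1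
Why: SN2 S-alkylation of the sulfinate at the primary allylic carbon should give the linear E-allylic sulfone.

**Step 9**
Reactants: 10 C25 allylic phenyl sulfone; 4 benzyl (2E,6E,10E)-12-bromofarnesyl ether
Product: 11 C40 sulfone benzyl ether (both C13 epimers)
Conditions: n-BuLi, THF, −78 °C; then 4, −78 to −30 °C
Reagents that add atoms: none
Why: The sulfonyl-stabilised allyl anion should be alkylated at its α-carbon by the allylic bromide (Julia-type sulfone coupling, SN2), creating the head-to-tail junction with all E-alkenes intact; the sulfonyl-bearing centre is removed in step 10.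

**Step 10**
Reactants: 11 C40 sulfone benzyl ether
Product: 12 (2E,6E,10E,14E,18E,22E,27R)-3,7,11,15,19,23,27,31-octamethyldotriaconta-2,6,10,14,18,22,30-heptaen-1-ol
Conditions: Li, EtNH2/THF, −78 °C
Reagents that add atoms: none
Why: Dissolving-metal reductive desulfonylation with simultaneous debenzylation, the standard end of a polyprenol sulfone coupling, should protonate the allyl anion at the former sulfonyl carbon and leave the 14E-alkene in place.

**Step 11**
Reactants: 12 (2E,6E,10E,14E,18E,22E,27R)-3,7,11,15,19,23,27,31-octamethyldotriaconta-2,6,10,14,18,22,30-heptaen-1-ol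
Product: 13 (2E,6E,10E,14E,18E,22E,27R)-1-bromo-3,7,11,15,19,23,27,31-octamethyldotriaconta-2,6,10,14,18,22,30-heptaene
Conditions: PBr3, pyridine (cat.), Et2O, −10 °C
Reagents that add atoms: phosphorus tribromide BrP(Br)Br
Why: Bromination of the primary allylic alcohol through its phosphite ester (SN2), as in step 7.

**Step 12**
Reactants: 13 C40 allylic bromide; 14 prop-1-yn-1-ylmagnesium bromide
Product: 15 (5E,9E,13E,17E,21E,25E,30R)-6,10,14,18,22,26,30,34-octamethylpentatriaconta-5,9,13,17,21,25,33-heptaen-2-yne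
Conditions: CuI (cat.), THF, 0 °C to rt
Reagents that add atoms: none
Why: Copper-catalysed coupling of an alkynyl Grignard reagent with a primary allylic bromide should occur by SN2 at the unhindered CH2 and not by SN2′ at the fully substituted γ-carbon, giving the skipped enyne with the 5E-alkene retained.

**Step 13**
Reactants: 16 hexacarbonylchromium Cr(CO)6; 17 phenyllithium PhLi
Product: 19 pentacarbonyl[methoxy(phenyl)methylidene]chromium (CO)5Cr=C(OMe)Ph, via lithium benzoylpentacarbonylchromate 18 (not isolated)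
Conditions: Et2O, 0 °C to rt; then Me3OBF4, CH2Cl2, 0 °C
Reagents that add atoms: trimethyloxonium tetrafluoroborate C[O+](C)C.F[B-](F)(F)F
Why: Fischer carbene synthesis: PhLi adds to a CO ligand and the resulting acyl metalate is O-methylated by the hard oxonium salt.

**Step 14**
Reactants: 15 C43 skipped enyne; 19 pentacarbonyl[methoxy(phenyl)methylidene]chromium
Product: 22 2-methyl-3-[(2E,6E,10E,14E,18E,22E,27R)-3,7,11,15,19,23,27,31-octamethyldotriaconta-2,6,10,14,18,22,30-heptaen-1-yl]naphthalene-1,4-dione, via tricarbonylchromium naphthol complex 20 (not isolated), via free methoxynaphthol 21 (not isolated)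
Conditions: 19 (1.3 equiv), t-BuOMe, 50 °C; then (NH4)2Ce(NO3)6, MeCN/H2O, 0 °C
Reagents that add atoms: water O
Why: Heating 19 releases one CO ligand, the alkyne of 15 inserts into the Cr=C bond (carbene carbon to the methyl-bearing alkyne carbon, the smaller substituent), a second CO ligand inserts to give a chromium-bound dienylketene whose ketene carbon closes onto the ortho carbon of the phenyl ring, and tautomerisation gives naphthol complex 20; (NH4)2Ce(NO3)6 then strips the Cr(CO)3 group to 21 and oxidises the para-methoxynaphthol to the quinone, water supplying the C1 oxygen and methanol leaving. The closest known reaction type is the Dötz benzannulation of aryl(alkoxy)carbene chromium complexes with internal alkynes, which has precedent with skipped enynes in syntheses of K vitamins. The one ring closed is the six-membered quinone ring, by 6π electrocyclisation of the dienylketene (overall a [3+2+1] assembly from carbene, alkyne and CO). No stereocentre is created, and the E-alkenes and the 27R centre are spectators. The step needs chemoselectivity for the alkyne over seven trisubstituted alkenes, which should hold because unactivated trisubstituted alkenes are not cyclopropanated by the methoxycarbene at 50 °C and the 5-ene cannot reach the vinylcarbene carbon; it needs no regiocontrol, because the benzo ring is unsubstituted and both insertion orientations converge on the same quinone.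

**Compound list**

1 | (2E,6E)-farnesol, (2E,6E)-3,7,11-trimethyldodeca-2,6,10-trien-1-ol | CC(C)=CCC/C(C)=C/CC/C(C)=C/CO | starting material
2 | benzyl (2E,6E)-farnesyl ether, {[(2E,6E)-3,7,11-trimethyldodeca-2,6,10-trien-1-yl]oxymethyl}benzene | CC(C)=CCC/C(C)=C/CC/C(C)=C/COCc1ccccc1 | intermediate
3 | (2E,6E,10E)-12-(benzyloxy)-2,6,10-trimethyldodeca-2,6,10-trien-1-ol | OC/C(C)=C/CC/C(C)=C/CC/C(C)=C/COCc1ccccc1 | intermediate
4 | benzyl (2E,6E,10E)-12-bromofarnesyl ether, {[(2E,6E,10E)-12-bromo-3,7,11-trimethyldodeca-2,6,10-trien-1-yl]oxymethyl}benzene | BrC/C(C)=C/CC/C(C)=C/CC/C(C)=C/COCc1ccccc1 | intermediate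
5 | (S)-citronellyl bromide, (6S)-8-bromo-2,6-dimethyloct-2-ene | CC(C)=CCC[C@H](C)CCBr | starting material
6 | (S)-citronellyl phenyl sulfone, {[(3S)-3,7-dimethyloct-6-en-1-yl]sulfonyl}benzene | CC(C)=CCC[C@H](C)CCS(=O)(=O)c1ccccc1 | intermediate
7 | C25 sulfone benzyl ether, {[(2E,6E,10E,15S)-3,7,11,15,19-pentamethyl-13-(phenylsulfonyl)icosa-2,6,10,18-tetraen-1-yl]oxymethyl}benzene, both C13 epimers | CC(C)=CCC[C@H](C)CC(S(=O)(=O)c1ccccc1)C/C(C)=C/CC/C(C)=C/CC/C(C)=C/COCc1ccccc1 | intermediate
8 | (2E,6E,10E,15R)-3,7,11,15,19-pentamethylicosa-2,6,10,18-tetraen-1-ol | CC(C)=CCC[C@H](C)CCC/C(C)=C/CC/C(C)=C/CC/C(C)=C/CO | intermediate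
9 | (2E,6E,10E,15R)-1-bromo-3,7,11,15,19-pentamethylicosa-2,6,10,18-tetraene | CC(C)=CCC[C@H](C)CCC/C(C)=C/CC/C(C)=C/CC/C(C)=C/CBr | intermediate
10 | C25 allylic phenyl sulfone, {[(2E,6E,10E,15R)-3,7,11,15,19-pentamethylicosa-2,6,10,18-tetraen-1-yl]sulfonyl}benzene | CC(C)=CCC[C@H](C)CCC/C(C)=C/CC/C(C)=C/CC/C(C)=C/CS(=O)(=O)c1ccccc1 | intermediate
11 | C40 sulfone benzyl ether, {[(2E,6E,10E,14E,18E,22E,27R)-3,7,11,15,19,23,27,31-octamethyl-13-(phenylsulfonyl)dotriaconta-2,6,10,14,18,22,30-heptaen-1-yl]oxymethyl}benzene, both C13 epimers | CC(C)=CCC[C@H](C)CCC/C(C)=C/CC/C(C)=C/CC/C(C)=C/C(S(=O)(=O)c1ccccc1)C/C(C)=C/CC/C(C)=C/CC/C(C)=C/COCc1ccccc1 | intermediate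
12 | (2E,6E,10E,14E,18E,22E,27R)-3,7,11,15,19,23,27,31-octamethyldotriaconta-2,6,10,14,18,22,30-heptaen-1-ol | CC(C)=CCC[C@H](C)CCC/C(C)=C/CC/C(C)=C/CC/C(C)=C/CC/C(C)=C/CC/C(C)=C/CC/C(C)=C/CO | intermediate
13 | C40 allylic bromide, (2E,6E,10E,14E,18E,22E,27R)-1-bromo-3,7,11,15,19,23,27,31-octamethyldotriaconta-2,6,10,14,18,22,30-heptaene | CC(C)=CCC[C@H](C)CCC/C(C)=C/CC/C(C)=C/CC/C(C)=C/CC/C(C)=C/CC/C(C)=C/CC/C(C)=C/CBr | intermediate
14 | prop-1-yn-1-ylmagnesium bromide CH3C≡CMgBr | CC#C[Mg]Br | starting material
15 | C43 skipped enyne, (5E,9E,13E,17E,21E,25E,30R)-6,10,14,18,22,26,30,34-octamethylpentatriaconta-5,9,13,17,21,25,33-heptaen-2-yne | CC(C)=CCC[C@H](C)CCC/C(C)=C/CC/C(C)=C/CC/C(C)=C/CC/C(C)=C/CC/C(C)=C/CC/C(C)=C/CC#CC | intermediate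
16 | hexacarbonylchromium Cr(CO)6 | [Cr].[C-]#[O+].[C-]#[O+].[C-]#[O+].[C-]#[O+].[C-]#[O+].[C-]#[O+] | starting material
17 | phenyllithium PhLi | [Li]c1ccccc1 | starting material
18 | lithium benzoylpentacarbonylchromate Li[(CO)5CrC(O)Ph] (CO ligands written as separate components) | [Li+].[O-]C(=[Cr])c1ccccc1.[C-]#[O+].[C-]#[O+].[C-]#[O+].[C-]#[O+].[C-]#[O+] | intermediate
19 | pentacarbonyl[methoxy(phenyl)methylidene]chromium (CO)5Cr=C(OMe)Ph (CO ligands written as separate components) | COC(=[Cr])c1ccccc1.[C-]#[O+].[C-]#[O+].[C-]#[O+].[C-]#[O+].[C-]#[O+] | intermediate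
20 | tricarbonylchromium naphthol complex, Cr(CO)3 bound η6 to the oxygenated ring of 21 (written as components; major regioisomer, the minor one converges on 22) | CC(C)=CCC[C@H](C)CCC/C(C)=C/CC/C(C)=C/CC/C(C)=C/CC/C(C)=C/CC/C(C)=C/CC/C(C)=C/Cc1c(C)c(OC)c2ccccc2c1O.[Cr].[C-]#[O+].[C-]#[O+].[C-]#[O+] | intermediate
21 | free methoxynaphthol, 4-methoxy-3-methyl-2-[(2E,6E,10E,14E,18E,22E,27R)-3,7,11,15,19,23,27,31-octamethyldotriaconta-2,6,10,14,18,22,30-heptaen-1-yl]naphthalen-1-ol | CC(C)=CCC[C@H](C)CCC/C(C)=C/CC/C(C)=C/CC/C(C)=C/CC/C(C)=C/CC/C(C)=C/CC/C(C)=C/Cc1c(C)c(OC)c2ccccc2c1O | intermediate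
22 | 2-methyl-3-[(2E,6E,10E,14E,18E,22E,27R)-3,7,11,15,19,23,27,31-octamethyldotriaconta-2,6,10,14,18,22,30-heptaen-1-yl]naphthalene-1,4-dione | CC(C)=CCC[C@H](C)CCC/C(C)=C/CC/C(C)=C/CC/C(C)=C/CC/C(C)=C/CC/C(C)=C/CC/C(C)=C/CC1=C(C)C(=O)c2ccccc2C1=O | target

**Step count and risks**

Total step count: 14. Longest linear sequence: 12 steps (steps 1, 2, 3, 5, 6, 7, 8, 9, 10, 11, 12 and 14, from farnesol).

Steps most likely to fail:

1. Step 14. The vinylcarbene and vinylketene intermediates may be diverted to indene, furan or cyclobutenone products instead of closing onto the phenyl ring, and the polyene may be attacked during the cerium work-up. The fallback gives up the ring construction and attaches the chain to a preformed naphthalene. It sets out from 13 and returns at 22. Purchased 2-bromo-1,4-dimethoxy-3-methylnaphthalene is converted with Mg in THF into (1,4-dimethoxy-3-methylnaphthalen-2-yl)magnesium bromide F1. F1 is alkylated by 13 with CuBr·SMe2 catalysis in THF at −20 °C (SN2 at the primary allylic carbon) to 1,4-dimethoxy-2-methyl-3-polyprenylnaphthalene F2. Oxidative demethylation of F2 with (NH4)2Ce(NO3)6 in MeCN/H2O at 0 °C should give 22.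

2. Step 2. Oxidation may be unselective among the three trisubstituted alkenes, and the product may over-oxidise to the enal. The fallback replaces allylic C–H oxidation by degradation and re-olefination. It sets out from 2 and returns at 3. NBS in THF/H2O at 0 °C should give the terminal bromohydrin F3, and K2CO3 in MeOH closes it to the terminal epoxide F4. HIO4 in THF/H2O cleaves F4 to the trisnor aldehyde F5. Wittig reaction of F5 with the stabilised ylide Ph3P=C(CH3)CO2Et in CH2Cl2 should give the E-enoate F6, and i-Bu2AlH in CH2Cl2 at −78 °C reduces F6 to 3.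

3. Step 10. Electron-transfer cleavage of the allylic sulfone may shift the 14-alkene, scramble its geometry or over-reduce an alkene. The fallback separates the two cleavages and removes the sulfone by a polar mechanism. It sets out from 11 and returns at 12. PdCl2(dppp) (cat.) and LiBHEt3 in THF at 0 °C should deliver hydride to the less hindered terminus of the π-allyl palladium intermediate and give the C40 benzyl ether F7. Lithium naphthalenide LiC10H8 in THF at −25 °C then removes the benzyl group to give 12.

**Further compounds**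

F1 | step 14 | (1,4-dimethoxy-3-methylnaphthalen-2-yl)magnesium bromide | COc1c(C)c([Mg]Br)c(OC)c2ccccc12
F2 | step 14 | 1,4-dimethoxy-2-methyl-3-[(2E,6E,10E,14E,18E,22E,27R)-3,7,11,15,19,23,27,31-octamethyldotriaconta-2,6,10,14,18,22,30-heptaen-1-yl]naphthalene | CC(C)=CCC[C@H](C)CCC/C(C)=C/CC/C(C)=C/CC/C(C)=C/CC/C(C)=C/CC/C(C)=C/CC/C(C)=C/Cc1c(C)c(OC)c2ccccc2c1OC
F3 | step 2 | (6E,10E)-12-(benzyloxy)-3-bromo-2,6,10-trimethyldodeca-6,10-dien-2-ol (racemic at C3) | CC(C)(O)C(Br)CC/C(C)=C/CC/C(C)=C/COCc1ccccc1
F4 | step 2 | 3-[(3E,7E)-9-(benzyloxy)-3,7-dimethylnona-3,7-dien-1-yl]-2,2-dimethyloxirane (racemic) | CC1(C)OC1CC/C(C)=C/CC/C(C)=C/COCc1ccccc1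
F5 | step 2 | (4E,8E)-10-(benzyloxy)-4,8-dimethyldeca-4,8-dienal | O=CCC/C(C)=C/CC/C(C)=C/COCc1ccccc1
F6 | step 2 | ethyl (2E,6E,10E)-12-(benzyloxy)-2,6,10-trimethyldodeca-2,6,10-trienoate | CCOC(=O)/C(C)=C/CC/C(C)=C/CC/C(C)=C/COCc1ccccc1
F7 | step 10 | {[(2E,6E,10E,14E,18E,22E,27R)-3,7,11,15,19,23,27,31-octamethyldotriaconta-2,6,10,14,18,22,30-heptaen-1-yl]oxymethyl}benzene | CC(C)=CCC[C@H](C)CCC/C(C)=C/CC/C(C)=C/CC/C(C)=C/CC/C(C)=C/CC/C(C)=C/CC/C(C)=C/COCc1ccccc1
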